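**Assumptions**
- Geranylacetone is used as the pure (5E) isomer (≥98 % E).
- The IDPi antipode written as (S,S) in step 3 stands for whichever antipode the first screen shows to give (S)-7.

Locants in names: azulene numbering for the 5-7 half (C1 = C(Me)–O, C4 = CMe2, C5 = side-chain carbon, C6 = C-methyl alkene carbon); 1-benzoxepine numbering for the 7-6 half.

**Retrosynthetic overview**
1. 23 ⇐ equatorial methyl addition to benzoxepanone 21 ⇐ one-flask diepoxide cascade of silyl enol ether 20, which closes the oxepane and then the cyclohexanone (last two rings).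
2. 20 ⇐ conjugate hydrosilylation of enone 19 ⇐ aldol condensation of diepoxy ketone 2 (double Shi epoxidation of geranylacetone 1) with aldehyde 16.
3. 16 ⇐ Claisen rearrangement (C7–O to C5–C chirality transfer) of allylic alcohol 14 ⇐ CBS reduction of cis-hydroazulenone 13.
4. 13 (seven-membered ring) ⇐ 7-exo enolate opening of cyclopentene oxide 11 ⇐ Z-enone 10 ⇐ aldehyde 7.
5. 7 ⇐ new enantioconvergent IDPi-catalysed allylation of silyl enol ether 5 by the cation from alcohol 4. Ring order: cyclopentane (from 3) → cycloheptene → oxepane → cyclohexane.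

**Route**

Step 1
Reactants: 1 (5E)-6,10-dimethylundeca-5,9-dien-2-one
Product: 2 4-[(2S,3S)-3-{2-[(2S)-3,3-dimethyloxiran-2-yl]ethyl}-3-methyloxiran-2-yl]butan-2-one
Conditions: ent-Shi ketone (L-fructose-derived, 0.6 equiv), Oxone, K2CO3, Bu4NHSO4, MeCN–DMM/aq. borate buffer pH 10.5, 0 °C
Reagents that add atoms: potassium peroxymonosulfate (Oxone), [K+].[O-]S(=O)(=O)OO
Why: Shi epoxidation: the chiral dioxirane delivers oxygen to the same face of both trisubstituted olefins through the spiro transition state, setting the three epoxide centres as S, while the saturated methyl ketone is inert under the cold buffered conditions.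

Step 2
Reactants: 3 3-methylcyclopent-2-en-1-one
Product: 4 rac-3-methylcyclopent-2-en-1-ol
Conditions: NaBH4, CeCl3·7H2O, MeOH, 0 °C
Reagents that add atoms: none
Why: Luche 1,2-reduction of the enone; the carbinol centre is left racemic because it is erased by ionisation in step 3.

Step 3
Reactants: 4 rac-3-methylcyclopent-2-en-1-ol; 5 trimethyl[(2-methylprop-1-en-1-yl)oxy]silane
Product: 7 2-methyl-2-[(1S)-3-methylcyclopent-2-en-1-yl]propanal, via allyl cation ion pair 6 (not isolated)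
Conditions: (S,S)-IDPi (confined imidodiphosphorimidate acid, 2 mol %), 5 (2.5 equiv), toluene, −60 °C
Reagents that add atoms: none
Why: Proposed new method: the IDPi acid (silylated in situ by 5) ionises both enantiomers of 4 to the same planar 1-methylcyclopentenyl cation held as a contact ion pair inside the chiral anion, 5 attacks the unsubstituted allyl terminus (the methylated terminus would give vicinal quaternary carbons) on the face left open by the anion to set C3a as S, and silyl transfer from the resulting oxocarbenium ion turns the catalyst over; the closest known chemistry is the racemic Lewis-acid SN1 allylation of silyl enol ethers with allylic alcohols and asymmetric counteranion-directed silylium (Mukaiyama-type) catalysis with IDPi anions.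

Step 4
Reactants: 7 2-methyl-2-[(1S)-3-methylcyclopent-2-en-1-yl]propanal
Product: 8 (3S)-3-[(3Z)-4-iodo-2-methylpent-3-en-2-yl]-1-methylcyclopent-1-ene
Conditions: EtPPh3Br, n-BuLi, THF; I2, −78 °C; NaHMDS, −20 °C; then 7, −78 → 0 °C
Reagents that add atoms: ethyltriphenylphosphonium bromide, CC[P+](c1ccccc1)(c1ccccc1)c1ccccc1.[Br-]; iodine, II
Why: Stork–Zhao olefination: the α-iodo ylide reacts through the kinetic cis-oxaphosphetane to give the Z-vinyl iodide, which places C4 and the future C7 cis as the ring closure needs.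

Step 5
Reactants: 8 (3S)-3-[(3Z)-4-iodo-2-methylpent-3-en-2-yl]-1-methylcyclopent-1-ene
Product: 10 (3Z)-3,5-dimethyl-5-[(1S)-3-methylcyclopent-2-en-1-yl]hex-3-en-2-one, via vinyllithium 9 (not isolated)
Conditions: t-BuLi (2.1 equiv), Et2O, −78 °C; MeC(O)N(OMe)Me, −78 → 0 °C
Reagents that add atoms: N-methoxy-N-methylacetamide, CC(=O)N(C)OC
Why: Iodine–lithium exchange with retention of alkene geometry followed by Weinreb amide acylation, which stops at the methyl ketone because the tetrahedral chelate survives until work-up.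

Step 6
Reactants: 10 (3Z)-3,5-dimethyl-5-[(1S)-3-methylcyclopent-2-en-1-yl]hex-3-en-2-one
Product: 11 (3Z)-3,5-dimethyl-5-[(1R,2R,5S)-5-methyl-6-oxabicyclo[3.1.0]hexan-2-yl]hex-3-en-2-one
Conditions: mCPBA, CH2Cl2, 0 °C
Reagents that add atoms: mCPBA (3-chloroperoxybenzoic acid), OOC(=O)c1cccc(Cl)c1
Why: Prilezhaev epoxidation: only the electron-rich ring olefin reacts (the hindered conjugated enone does not), and the peracid approaches anti to the quaternary side chain on the neighbouring carbon, which fixes the oxygen on C1 and C8a trans to C4.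

Step 7
Reactants: 11 (3Z)-3,5-dimethyl-5-[(1R,2R,5S)-5-methyl-6-oxabicyclo[3.1.0]hexan-2-yl]hex-3-en-2-one
Product: 13 (1S,3aS,8aS)-1,4,4,6-tetramethyl-1-(triethylsilyloxy)-2,3,3a,4,8,8a-hexahydroazulen-7(1H)-one, via lithium alkoxide 12 (not isolated)
Conditions: LiHMDS, THF, −78 → 40 °C; then TESOTf, −78 → 0 °C
Reagents that add atoms: triethylsilyl trifluoromethanesulfonate, CC[Si](CC)(CC)OS(=O)(=O)C(F)(F)F
Why: Intramolecular enolate alkylation (7-exo-tet epoxide opening): the only enolisable position is the methyl group (no γ-hydrogen), and its carbon attacks C8a anti to the C–O bond from the face that carries the tether, so C8a is inverted to give the cis ring fusion and the C1 oxygen ends trans to the new bond before being capped as the TES ether.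

Step 8
Reactants: 13 (1S,3aS,8aS)-1,4,4,6-tetramethyl-1-(triethylsilyloxy)-2,3,3a,4,8,8a-hexahydroazulen-7(1H)-one
Product: 14 (1S,3aS,7R,8aS)-1,4,4,6-tetramethyl-1-(triethylsilyloxy)-1,2,3,3a,4,7,8,8a-octahydroazulen-7-ol
Conditions: (S)-Me-CBS (20 mol %), BH3·SMe2, THF, −30 °C; MeOH quench
Reagents that add atoms: none
Why: CBS reduction under catalyst control, with the α-methyl alkenyl arm as the large group, is expected to give the 7R alcohol whose oxygen lies on the face opposite the ring-fusion hydrogens.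

Step 9
Reactants: 14 (1S,3aS,7R,8aS)-1,4,4,6-tetramethyl-1-(triethylsilyloxy)-1,2,3,3a,4,7,8,8a-octahydroazulen-7-ol
Product: 16 2-[(1S,3aS,5R,8aS)-1,4,4,6-tetramethyl-1-(triethylsilyloxy)-1,2,3,3a,4,5,8,8a-octahydroazulen-5-yl]acetaldehyde, via allyl vinyl ether 15 (not isolated)
Conditions: [Ir(cod)Cl]2 (2 mol %), NaOAc (5 mol %), vinyl acetate, toluene, 100 °C; then 150 °C (sealed tube)
Reagents that add atoms: vinyl acetate, CC(=O)OC=C
Why: Iridium-catalysed vinyl transfer followed by Claisen rearrangement: the suprafacial [3,3] shift moves the C7–O bond to a C5–C bond on the same ring face (C5 = R) and leaves the C6=C7 olefin in its final position.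

Step 10
Reactants: 2 4-[(2S,3S)-3-{2-[(2S)-3,3-dimethyloxiran-2-yl]ethyl}-3-methyloxiran-2-yl]butan-2-one; 16 2-[(1S,3aS,5R,8aS)-1,4,4,6-tetramethyl-1-(triethylsilyloxy)-1,2,3,3a,4,5,8,8a-octahydroazulen-5-yl]acetaldehyde
Product: 19 (4E)-1-[(2S,3S)-3-{2-[(2S)-3,3-dimethyloxiran-2-yl]ethyl}-3-methyloxiran-2-yl]-6-[(1S,3aS,5R,8aS)-1,4,4,6-tetramethyl-1-(triethylsilyloxy)-1,2,3,3a,4,5,8,8a-octahydroazulen-5-yl]hex-4-en-3-one, via lithium aldolate 17 (not isolated), via mesylate 18 (not isolated)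
Conditions: 2 (1.5 equiv), LDA, THF, −78 °C; 16; then MsCl, −78 → 0 °C; DBU, 23 °C
Reagents that add atoms: none
Why: Directed aldol addition of the kinetic methyl-ketone enolate (epoxides are untouched at −78 °C) followed by mesylation and E1cB elimination gives the E-enone, and the small amounts of diastereomers that stem from the minor enantiomer of either fragment are removed here by chromatography.

Step 11
Reactants: 19 the E-enone from step 10
Product: 20 triethyl{[(3Z)-1-[(2S,3S)-3-{2-[(2S)-3,3-dimethyloxiran-2-yl]ethyl}-3-methyloxiran-2-yl]-6-[(1S,3aS,5R,8aS)-1,4,4,6-tetramethyl-1-(triethylsilyloxy)-1,2,3,3a,4,5,8,8a-octahydroazulen-5-yl]hex-3-en-3-yl]oxy}silane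
Conditions: RhCl(PPh3)3 (1 mol %), Et3SiH, THF, 50 °C
Reagents that add atoms: triethylsilane, CC[SiH](CC)CC
Why: Rhodium-catalysed conjugate (1,4-) hydrosilylation gives the Z silyl enol ether with the double bond fixed on the side-chain side of the ketone, a regiochemistry that direct enolisation could not provide.

Step 12
Reactants: 20 the Z silyl enol ether from step 11
Product: 21 (3S,5aS,6S,9aS)-6-{2-[(1S,3aS,5R,8aS)-1,4,4,6-tetramethyl-1-(triethylsilyloxy)-1,2,3,3a,4,5,8,8a-octahydroazulen-5-yl]ethyl}-2,2,5a-trimethyl-3-(trimethylsilyloxy)octahydro-1-benzoxepin-7(2H)-one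
Conditions: TMSOTf (1.2 equiv), 2,6-di-tert-butyl-4-methylpyridine, CH2Cl2, −78 °C
Reagents that add atoms: trimethylsilyl trifluoromethanesulfonate, C[Si](C)(C)OS(=O)(=O)C(F)(F)F
Why: Epoxide-opening oxa-/carbacyclisation cascade: silylation of the terminal epoxide lets the inner epoxide oxygen attack its tertiary carbon (oxepane, C3 and C9a retained), and the enol silane then opens the resulting epoxonium ion at its tertiary carbon with inversion through a chair transition state, which gives the trans ring fusion (C5a) and the equatorial side chain (C6, also the thermodynamic epimer).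

Step 13
Reactants: 21 the benzoxepanone from step 12
Product: 23 (3S,5aS,6S,7R,9aS)-6-{2-[(1S,3aS,5R,8aS)-1-hydroxy-1,4,4,6-tetramethyl-1,2,3,3a,4,5,8,8a-octahydroazulen-5-yl]ethyl}-2,2,5a,7-tetramethyldecahydro-1-benzoxepine-3,7-diol, via bis-silyl ether 22 (not isolated)
Conditions: MeLi, CeCl3, THF, −78 °C; then TBAF, THF, 40 °C
Reagents that add atoms: methyllithium, [Li]C
Why: Organocerium 1,2-addition without enolisation: the methyl group enters equatorially because axial attack is blocked by the 1,3-diaxial angular methyl, which gives the axial C7 hydroxyl cis to the side chain (7R), and fluoride then removes both silyl ethers.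

**Compound list**
1 | (5E)-6,10-dimethylundeca-5,9-dien-2-one | CC(=O)CC/C=C(\C)CCC=C(C)C | starting material
2 | 4-[(2S,3S)-3-{2-[(2S)-3,3-dimethyloxiran-2-yl]ethyl}-3-methyloxiran-2-yl]butan-2-one | CC(=O)CC[C@@H]1O[C@@]1(C)CC[C@@H]1OC1(C)C | intermediate
3 | 3-methylcyclopent-2-en-1-one | CC1=CC(=O)CC1 | starting material
4 | rac-3-methylcyclopent-2-en-1-ol | CC1=CC(O)CC1 | intermediate
5 | trimethyl[(2-methylprop-1-en-1-yl)oxy]silane | CC(C)=CO[Si](C)(C)C | starting material
6 | 3-methylcyclopent-2-en-1-ylium (contact ion pair with the IDPi anion) | CC1=C[CH+]CC1 | intermediate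
7 | 2-methyl-2-[(1S)-3-methylcyclopent-2-en-1-yl]propanal | CC1=C[C@H](CC1)C(C)(C)C=O | intermediate
8 | (3S)-3-[(3Z)-4-iodo-2-methylpent-3-en-2-yl]-1-methylcyclopent-1-ene | CC1=C[C@H](CC1)C(C)(C)/C=C(/C)I | intermediate
9 | vinyllithium from 8 (C–Li in place of C–I, geometry retained) | CC1=C[C@H](CC1)C(C)(C)/C=C(/C)[Li] | intermediate
10 | (3Z)-3,5-dimethyl-5-[(1S)-3-methylcyclopent-2-en-1-yl]hex-3-en-2-one | CC1=C[C@H](CC1)C(C)(C)/C=C(/C)C(C)=O | intermediate
11 | (3Z)-3,5-dimethyl-5-[(1R,2R,5S)-5-methyl-6-oxabicyclo[3.1.0]hexan-2-yl]hex-3-en-2-one | CC(=O)/C(C)=C\C(C)(C)[C@H]1CC[C@]2(C)O[C@H]12 | intermediate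
12 | lithium (1S,3aS,8aS)-1,4,4,6-tetramethyl-7-oxo-1,2,3,3a,4,7,8,8a-octahydroazulen-1-olate | CC1=CC(C)(C)[C@H]2CC[C@](C)(O[Li])[C@H]2CC1=O | intermediate
13 | (1S,3aS,8aS)-1,4,4,6-tetramethyl-1-(triethylsilyloxy)-2,3,3a,4,8,8a-hexahydroazulen-7(1H)-one | CC1=CC(C)(C)[C@H]2CC[C@](C)(O[Si](CC)(CC)CC)[C@H]2CC1=O | intermediate
14 | (1S,3aS,7R,8aS)-1,4,4,6-tetramethyl-1-(triethylsilyloxy)-1,2,3,3a,4,7,8,8a-octahydroazulen-7-ol | CC1=CC(C)(C)[C@H]2CC[C@](C)(O[Si](CC)(CC)CC)[C@H]2C[C@H]1O | intermediate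
15 | 7-O-vinyl ether of 14 | CC1=CC(C)(C)[C@H]2CC[C@](C)(O[Si](CC)(CC)CC)[C@H]2C[C@H]1OC=C | intermediate
16 | 2-[(1S,3aS,5R,8aS)-1,4,4,6-tetramethyl-1-(triethylsilyloxy)-1,2,3,3a,4,5,8,8a-octahydroazulen-5-yl]acetaldehyde | CC1=CC[C@H]2[C@H](CC[C@]2(C)O[Si](CC)(CC)CC)C(C)(C)[C@@H]1CC=O | intermediate
17 | lithium aldolate of 2 and 16 (5-oxido-hexan-3-one, both C5 epimers) | CC1=CC[C@H]2[C@H](CC[C@]2(C)O[Si](CC)(CC)CC)C(C)(C)[C@@H]1CC(O[Li])CC(=O)CC[C@@H]1O[C@@]1(C)CC[C@@H]1OC1(C)C | intermediate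
18 | 5-mesyloxy ketone from 17 | CC1=CC[C@H]2[C@H](CC[C@]2(C)O[Si](CC)(CC)CC)C(C)(C)[C@@H]1CC(OS(C)(=O)=O)CC(=O)CC[C@@H]1O[C@@]1(C)CC[C@@H]1OC1(C)C | intermediate
19 | (4E)-1-[(2S,3S)-3-{2-[(2S)-3,3-dimethyloxiran-2-yl]ethyl}-3-methyloxiran-2-yl]-6-[(1S,3aS,5R,8aS)-1,4,4,6-tetramethyl-1-(triethylsilyloxy)-1,2,3,3a,4,5,8,8a-octahydroazulen-5-yl]hex-4-en-3-one | CC1=CC[C@H]2[C@H](CC[C@]2(C)O[Si](CC)(CC)CC)C(C)(C)[C@@H]1C/C=C/C(=O)CC[C@@H]1O[C@@]1(C)CC[C@@H]1OC1(C)C | intermediate
20 | (3Z)-3-triethylsilyloxy-hex-3-ene derived from 19 (Z silyl enol ether) | CC1=CC[C@H]2[C@H](CC[C@]2(C)O[Si](CC)(CC)CC)C(C)(C)[C@@H]1CC/C=C(\O[Si](CC)(CC)CC)CC[C@@H]1O[C@@]1(C)CC[C@@H]1OC1(C)C | intermediate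
21 | (3S,5aS,6S,9aS)-6-{2-[(1S,3aS,5R,8aS)-1,4,4,6-tetramethyl-1-(triethylsilyloxy)-1,2,3,3a,4,5,8,8a-octahydroazulen-5-yl]ethyl}-2,2,5a-trimethyl-3-(trimethylsilyloxy)octahydro-1-benzoxepin-7(2H)-one | CC1=CC[C@H]2[C@H](CC[C@]2(C)O[Si](CC)(CC)CC)C(C)(C)[C@@H]1CC[C@H]1[C@]2(C)CC[C@H](O[Si](C)(C)C)C(C)(C)O[C@H]2CCC1=O | intermediate
22 | 1-O-triethylsilyl-3-O-trimethylsilyl ether of 23 (formed as its metal alkoxide) | CC1=CC[C@H]2[C@H](CC[C@]2(C)O[Si](CC)(CC)CC)C(C)(C)[C@@H]1CC[C@H]1[C@]2(C)CC[C@H](O[Si](C)(C)C)C(C)(C)O[C@H]2CC[C@@]1(C)O | intermediate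
23 | (3S,5aS,6S,7R,9aS)-6-{2-[(1S,3aS,5R,8aS)-1-hydroxy-1,4,4,6-tetramethyl-1,2,3,3a,4,5,8,8a-octahydroazulen-5-yl]ethyl}-2,2,5a,7-tetramethyldecahydro-1-benzoxepine-3,7-diol (CNP0183476.2) | CC1=CC[C@H]2[C@H](CC[C@]2(C)O)C(C)(C)[C@@H]1CC[C@H]1[C@]2(C)CC[C@H](O)C(C)(C)O[C@H]2CC[C@@]1(C)O | target

**Step count and risks**

Total: 13 steps. Longest linear sequence: 12 steps (3 → 23, steps 2–13); the other branch (1 → 2) joins at step 10.

Most likely to fail:

Step 3 (the proposed new ion-pair allylation; risks are low ee and loss of the cation by elimination). The fallback uses known chemistry and runs from 4 back to 7. A lipase-catalysed kinetic resolution (Novozym 435, vinyl acetate, hexane, taken to about 55–60 % conversion) leaves (1S)-3-methylcyclopent-2-en-1-ol F1 and removes the expected fast-reacting enantiomer as (1R)-3-methylcyclopent-2-en-1-yl acetate F2. F1 is converted with methyl chloroformate and pyridine into methyl (1S)-3-methylcyclopent-2-en-1-yl carbonate F3. Pd2(dba)3/dppe-catalysed allylic alkylation of silyl enol ether 5 with F3 (ionisation and outer-sphere attack each with inversion, attack at the unsubstituted allyl terminus) then gives 7 with overall retention.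

Step 7 (seven-membered ring closure by a ketone enolate on a trisubstituted epoxide; risks are O-alkylation and slow opening). The fallback runs from 11 to 13 and replaces the enolate by an azaenolate. Condensation of 11 with 1,1-dimethylhydrazine gives the N,N-dimethylhydrazone of 11 F4. LDA then generates the methyl azaenolate, which opens the epoxide in the same 7-exo sense to the cyclised hydroxy hydrazone F5. Buffered CuCl2 hydrolysis releases the free hydroxy enone F6, and TESOTf with 2,6-lutidine gives 13.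

Step 12 (late-stage cascade on the fully assembled substrate; modest yields are typical for this reaction class). The fallback runs from 2 to 21 and moves the cascade ahead of the fragment union. The kinetic enolate of 2 is C-phosphinylated with ClP(OEt)2 and oxidised in air to the β-ketophosphonate F7. TMSCl and Et3N give its silyl enol ether F8, and the same TMSOTf cascade on this small substrate gives the bicyclic β-ketophosphonate F9. A Horner–Wadsworth–Emmons reaction of F9 with 16 gives the exocyclic enone F10. L-Selectride conjugate reduction with thermodynamic protonation then gives 21.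

Further compounds
F1 | step 3 | (1S)-3-methylcyclopent-2-en-1-ol | CC1=C[C@H](CC1)O
F2 | step 3 | (1R)-3-methylcyclopent-2-en-1-yl acetate | CC1=C[C@@H](CC1)OC(C)=O
F3 | step 3 | methyl (1S)-3-methylcyclopent-2-en-1-yl carbonate | CC1=C[C@H](CC1)OC(=O)OC
F4 | step 7 | N,N-dimethylhydrazone of 11 | CN(C)N=C(C)/C(C)=C\C(C)(C)[C@H]1CC[C@]2(C)O[C@H]12
F5 | step 7 | (1S,3aS,8aS)-7-(2,2-dimethylhydrazinylidene)-1,4,4,6-tetramethyl-1,2,3,3a,4,7,8,8a-octahydroazulen-1-ol | CC1=CC(C)(C)[C@H]2CC[C@](C)(O)[C@H]2CC1=NN(C)C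
F6 | step 7 | (1S,3aS,8aS)-1-hydroxy-1,4,4,6-tetramethyl-2,3,3a,4,8,8a-hexahydroazulen-7(1H)-one | CC1=CC(C)(C)[C@H]2CC[C@](C)(O)[C@H]2CC1=O
F7 | step 12 | diethyl {4-[(2S,3S)-3-{2-[(2S)-3,3-dimethyloxiran-2-yl]ethyl}-3-methyloxiran-2-yl]-2-oxobutyl}phosphonate | CCOP(=O)(OCC)CC(=O)CC[C@@H]1O[C@@]1(C)CC[C@@H]1OC1(C)C
F8 | step 12 | trimethylsilyl enol ether of F7 | CCOP(=O)(OCC)C=C(O[Si](C)(C)C)CC[C@@H]1O[C@@]1(C)CC[C@@H]1OC1(C)C
F9 | step 12 | diethyl [(3S,5aR,9aS)-2,2,5a-trimethyl-7-oxo-3-(trimethylsilyloxy)decahydro-1-benzoxepin-6-yl]phosphonate (C6 epimers) | CCOP(=O)(OCC)C1[C@]2(C)CC[C@H](O[Si](C)(C)C)C(C)(C)O[C@H]2CCC1=O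
F10 | step 12 | 6-ylidene enone from F9 and 16 (E/Z mixture) | CC1=CC[C@H]2[C@H](CC[C@]2(C)O[Si](CC)(CC)CC)C(C)(C)[C@@H]1CC=C1[C@]2(C)CC[C@H](O[Si](C)(C)C)C(C)(C)O[C@H]2CCC1=O
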